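The earlier runs and the new flask are calculated with constants of no real substance; noise was put on by code.

In a one-step world, Q passes to J by a single step at a fixed molar rate, so a flask's percent is that rate times its running time, divided by its charge. That is my view of these flasks; the forecast shares it for the heavy charges and parts from it at west.

in all of them: D 200 mM (held)

|  | Q | remark | time |
|---|---|---|---|
| teal | 1.7 M | run made earlier |  |
| south | 2.5 M |  | 3.0 h |
| south-east | 0.80 M |  | 3.0 h |
| south-west | 1.5 M |  | 3.0 h |
| west | 0.40 M |  | 3.0 h |

- teal (time / min: J / %): 15.0: 0.7; 30.0: 2.3; 50.0: 4.4; 60.0: 5.1; 80.0: 7.0; 90.0: 7.8; 120: 11.0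

(standard deviation of a reading: 0.3 percentage points)

- ranking by amount of J, in percent of the Q charged, from high to low, at 3.0 h (south / south-east / south-west / west)
- the amount of J, in percent of the Q charged of the flask you put first, at 3.0 h
- the amount of J, in percent of the Q charged of the flask you put last, at 3.0 h

Teal, a slurry of solid Q under held D, climbs on a straight line after a short lag, which reads as a zero-order rate. Its second and last readings, each with a scatter of 0.3 percentage points, give 0.0986 M h⁻¹: this is the molar make, the J formed per litre per hour while solid Q stands. Running that line back from the second reading gives a lag of 6.21 min.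

My reckoning then puts 0.286 M of J in every flask at 3.0 h. That is 11.4% for south and 71.5% for west. West's charge of 0.40 M is larger than that amount, and at the make it lasts until 4.16 h, later than the reading.

The forecast gives west > south-east > south-west > south, with 11.1% for the last flask and 45% for the first. It allows that west may tail off, and of that number it says “Solubility is unknown, so west is uncertain”. We agree on the order and on south, and differ on west.

The flask gives west > south-east > south-west > south, with west at 69.7% and south at 11.2%. West stands 25 points above the forecast and 1.7 points below my line.

    Q ⇌ E, rate k1*(cs1 - [E]) while solid is left; crystals form when [E] > cs1 (solubility = 0.130 M, k = 0.0123 min⁻¹)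
    E + X → J (k = 4.08 M⁻¹ min⁻¹)
    D ⇌ X, rate k3*(csat - [X]) (kL = 0.0472 min⁻¹)
    X → Z (k = 0.00347 min⁻¹)

In south at 0.997 h, the rate at which E is made over the rate at which it is used up is 0.995, and E stands at 0.100% of the charge at 1.50 h and 0.0990% at 3.00 h. In west at 3.00 h, E is 0.619% and Q is still 29.7% of the charge. The make reckons that charge used by 4.16 h, later than the reading, and the forecast's tail has its region past that reckoned time. South with 1.0 M of Q is reckoned by the make at 28.6%, and that flask holds 27.9% of J.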